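**Overview**

- Retrosynthesis: the C4 methyl ether is read back to a phenol and the C7 hydroxyl to C7–H2 (through a para-quinone methide); then the C1'–C2 spiro bond is cut, then the central C8–C8' bond, then the N-acyl bond to the auxiliary.
- Enabling feature: spiro carbon C1' of the 2,6-dimethoxycyclohexa-2,5-dienone is tied to aryl carbon C2 by the seven-membered ring C1'–C7'–C8'(Me)–C8(Me)–C7–C1–C2. Without the 7-OH and with 4-OH for 4-OMe, opening that bond leaves a C2-symmetric (8R,8'R)-2,3-dimethyl-1,4-bis(4-hydroxy-3,5-dimethoxyphenyl)butane, so it does not matter which phenol is oxidised.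
- Forward order: both six-membered rings come unchanged from sinapic acid; the chain is joined at C8–C8' by oxidative homocoupling of an N-acyloxazolidinone enolate; the two carbonyl carbons are taken down to methyl groups; PhI(OAc)2 then closes the seven-membered ring and creates the spirodienone in one step.
- Stereochemistry: C8 and C8' arise together as the R,R pair under control of two (S)-4-benzyloxazolidinones; C7 is set last, by addition of water to the ring-held quinone methide anti to the C8 methyl group (7,8-trans); the spiro carbon has two identical arms and is not a stereocentre.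
- Finish: O-methylation of the remaining phenol.

Key step: step 10

Remark (one assumption on the chemistry): the 7,8-trans alcohol is taken to be both the kinetic and the thermodynamic product of quinone methide hydration. Lignan locants are used (aryl ring C1–C6 with C7 on C1; dienone ring C1'–C6' with C7' on the spiro carbon C1'); the target is (7R,8S,8'R), and 8S instead of the 8R of the 7-deoxy compounds is only a change of substituent priority, not of geometry.

**Route**

Step 1
Reactants: 1 sinapic acid
Product: 2 3-(4-hydroxy-3,5-dimethoxyphenyl)propanoic acid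
Conditions: H2 (1 atm), 10% Pd/C, MeOH, rt
Reagents that add atoms: none
Why: Heterogeneous catalytic hydrogenation should saturate only the conjugated C=C, since the electron-rich arene, the phenol and the acid are inert to H2 over Pd/C at room temperature.

Step 2
Reactants: 2 3-(4-hydroxy-3,5-dimethoxyphenyl)propanoic acid
Product: 3 benzyl 3-(4-benzyloxy-3,5-dimethoxyphenyl)propanoate
Conditions: BnBr (2.4 equiv), K2CO3, DMF, 60 °C
Reagents that add atoms: benzyl bromide, BrCc1ccccc1
Why: Williamson alkylation of the phenoxide, accompanied by carboxylate alkylation, should install the benzyl ether that carries the phenol through the enolate, hydride and sulfonate chemistry.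

Step 3
Reactants: 3 benzyl 3-(4-benzyloxy-3,5-dimethoxyphenyl)propanoate
Product: 4 3-(4-benzyloxy-3,5-dimethoxyphenyl)propanoic acid
Conditions: LiOH·H2O, THF/MeOH/H2O, rt; then 1 M HCl
Reagents that add atoms: lithium hydroxide, [Li+].[OH-]
Why: Saponification by acyl–oxygen cleavage should free the acid while the aryl benzyl ether, which has no comparable cleavage path, stays intact.

Step 4
Reactants: 4 3-(4-benzyloxy-3,5-dimethoxyphenyl)propanoic acid; 5 (S)-4-benzyloxazolidin-2-one
Product: 7 (S)-4-benzyl-3-[3-(4-benzyloxy-3,5-dimethoxyphenyl)propanoyl]oxazolidin-2-one, via pivalic mixed anhydride 6 (not isolated)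
Conditions: t-BuCOCl, Et3N, THF, −20 °C; then LiCl, 5, −20 °C to rt
Reagents that add atoms: none
Why: Mixed-anhydride N-acylation, in which the LiCl/Et3N-activated oxazolidinone attacks the less hindered carbonyl of the pivalic anhydride, is a standard way to load this auxiliary and creates no stereocentre.

Step 5
Reactants: 7 (S)-4-benzyl-3-[3-(4-benzyloxy-3,5-dimethoxyphenyl)propanoyl]oxazolidin-2-one (two molecules)
Product: 9 (2R,3R)-2,3-bis(4-benzyloxy-3,5-dimethoxybenzyl)-1,4-bis[(S)-4-benzyl-2-oxooxazolidin-3-yl]butane-1,4-dione, via lithium Z-enolate 8 (not isolated)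
Conditions: LiN(iPr)2 (1.1 equiv), THF, −78 °C; then TiCl4 (1.1 equiv), −78 °C to rt
Reagents that add atoms: none
Why: Oxidative enolate homocoupling, in which the chelated Z-enolate is transmetallated to a tetravalent titanium enolate that releases trivalent titanium and an α-acyl radical, should join the two halves on the enolate faces turned away from the 4-benzyl groups (the facial sense of alkylations with this auxiliary), so that C8 and C8' are created together as the R,R pair.

Step 6
Reactants: 9 (2R,3R)-bis-imide
Product: 10 (2R,3R)-2,3-bis(4-benzyloxy-3,5-dimethoxybenzyl)butane-1,4-diol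
Conditions: LiBH4 (excess), THF/MeOH, 0 °C to rt
Reagents that add atoms: none
Why: Borohydride reduction of N-acyloxazolidinones at the exocyclic carbonyl should give both primary alcohols (a transient lactone would be reduced as well) and release the auxiliary without enolising, and hence without epimerising, the α-carbons.

Step 7
Reactants: 10 (2R,3R)-2,3-bis(4-benzyloxy-3,5-dimethoxybenzyl)butane-1,4-diol
Product: 11 (2R,3R)-2,3-bis(4-benzyloxy-3,5-dimethoxybenzyl)butane-1,4-diyl bis(methanesulfonate)
Conditions: MsCl (3 equiv), Et3N, CH2Cl2, 0 °C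
Reagents that add atoms: methanesulfonyl chloride, CS(=O)(=O)Cl
Why: Sulfonylation of the two primary alcohols with excess reagent is fast at 0 °C and should outrun cyclisation of a mono-mesylate to the tetrahydrofuran.

Step 8
Reactants: 11 (2R,3R)-bis(methanesulfonate)
Product: 12 (2R,3R)-1,4-bis(4-benzyloxy-3,5-dimethoxyphenyl)-2,3-dimethylbutane
Conditions: LiAlH4, THF, 0 °C to reflux
Reagents that add atoms: none
Why: SN2 displacement of primary sulfonates by hydride, the standard way from 2,3-dibenzylbutane-1,4-diols to 2,3-dimethyl-1,4-diarylbutanes, should give both methyl groups without touching the stereocentres or the benzyl ethers.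

Step 9
Reactants: 12 (2R,3R)-1,4-bis(4-benzyloxy-3,5-dimethoxyphenyl)-2,3-dimethylbutane
Product: 13 4,4'-[(2R,3R)-2,3-dimethylbutane-1,4-diyl]bis(2,6-dimethoxyphenol)
Conditions: H2 (1 atm), 10% Pd/C, EtOAc/MeOH, rt
Reagents that add atoms: none
Why: Hydrogenolysis of the two aryl benzyl ethers should unveil both phenols under neutral conditions, nothing else in the molecule being reducible.

Step 10
Reactants: 13 4,4'-[(2R,3R)-2,3-dimethylbutane-1,4-diyl]bis(2,6-dimethoxyphenol)
Product: 14 7-deoxy spirodienone phenol (8R,8'R)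
Conditions: PhI(OAc)2 (1.0 equiv, slow addition), solid NaHCO3, (CF3)2CHOH/CH2Cl2 1:1, 0.01 M, −20 °C
Reagents that add atoms: none
Why: Ligand exchange of one phenol on the trivalent iodine of PhI(OAc)2 and loss of iodobenzene and acetate give, in the ionising but non-nucleophilic fluoroalcohol, a phenoxenium-type cation whose charge sits on the two methoxy-bearing ortho carbons and on the chain-bearing para carbon C1'. C2 of the other ring, activated by one ortho and one para methoxy group, attacks C1' and the arenium ion loses a proton; this is the hypervalent-iodine para-ipso phenol–arene coupling established for phenolic 1,4-diarylbutane and dibenzylbutyrolactone lignans. The seven-membered ring C1'–C7'–C8'–C8–C7–C1–C2 closes in a 7-exo-trig spiro mode with respect to the cyclohexadienyl cation, and the oxidised ring becomes the 2,6-dimethoxycyclohexa-2,5-dienone. No stereocentre is created, because the spiro carbon carries two identical dienone arms, and C8 and C8' lie away from the reacting atoms and cannot epimerise. The step needs chemoselectivity only: the C2 axis makes the two phenols equivalent and the local symmetry of each ring makes C2 and C6 equivalent, so every productive pathway gives the same compound, the methoxy groups block ortho C–C coupling, and one equivalent of oxidant added slowly at high dilution and low temperature should limit oxidation of the product phenol. Solid NaHCO3 takes up the acetic acid so that the dienone does not rearrange (dienone–phenol) to the dibenzocyclooctadiene.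

Step 11
Reactants: 14 7-deoxy spirodienone phenol (8R,8'R)
Product: 16 7-hydroxy spirodienone phenol (7R,8S,8'R), via para-quinone methide 15 (not isolated)
Conditions: Ag2O, CH2Cl2, rt, dark; filter through Celite; then THF/H2O, cat. citric acid (pH 3–4), 0 °C to rt
Reagents that add atoms: water, O
Why: Ag2O dehydrogenates 4-alkyl-2,6-dimethoxyphenols to their para-quinone methides, and acid-catalysed 1,6-addition of water to the exocyclic carbon C7 restores the aromatic ring, water entering anti to the adjacent C8 methyl group so that C7 is formed as the 7,8-trans (7R) alcohol, a preference that reversible re-ionisation under the mildly acidic conditions should reinforce.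

Step 12
Reactants: 16 7-hydroxy spirodienone phenol (7R,8S,8'R)
Product: 17 target CNP0288561.1
Conditions: MeI, K2CO3, acetone, rt
Reagents that add atoms: iodomethane, CI
Why: Williamson O-methylation under weak base should be selective for the phenol over the secondary benzylic alcohol, and carbonate does not affect the dienone, which has no enolisable position.

**Compound list**

1 | sinapic acid, (E)-3-(4-hydroxy-3,5-dimethoxyphenyl)prop-2-enoic acid | COc1cc(/C=C/C(=O)O)cc(OC)c1O | starting material
2 | 3-(4-hydroxy-3,5-dimethoxyphenyl)propanoic acid | COc1cc(CCC(=O)O)cc(OC)c1O | intermediate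
3 | benzyl 3-(4-benzyloxy-3,5-dimethoxyphenyl)propanoate | COc1cc(CCC(=O)OCc2ccccc2)cc(OC)c1OCc1ccccc1 | intermediate
4 | 3-(4-benzyloxy-3,5-dimethoxyphenyl)propanoic acid | COc1cc(CCC(=O)O)cc(OC)c1OCc1ccccc1 | intermediate
5 | (S)-4-benzyloxazolidin-2-one (chiral auxiliary) | O=C1N[C@@H](Cc2ccccc2)CO1 | starting material
6 | 3-(4-benzyloxy-3,5-dimethoxyphenyl)propanoic pivalic anhydride | COc1cc(CCC(=O)OC(=O)C(C)(C)C)cc(OC)c1OCc1ccccc1 | intermediate
7 | (S)-4-benzyl-3-[3-(4-benzyloxy-3,5-dimethoxyphenyl)propanoyl]oxazolidin-2-one | COc1cc(CCC(=O)N2[C@@H](Cc3ccccc3)COC2=O)cc(OC)c1OCc1ccccc1 | intermediate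
8 | lithium Z-enolate of 7 (OLi cis to the arylmethyl group) | [Li]O/C(=C\Cc1cc(OC)c(OCc2ccccc2)c(OC)c1)N1[C@@H](Cc2ccccc2)COC1=O | intermediate
9 | (2R,3R)-2,3-bis(4-benzyloxy-3,5-dimethoxybenzyl)-1,4-bis[(S)-4-benzyl-2-oxooxazolidin-3-yl]butane-1,4-dione | O=C(N1[C@@H](Cc2ccccc2)COC1=O)[C@H](Cc1cc(OC)c(OCc2ccccc2)c(OC)c1)[C@@H](Cc1cc(OC)c(OCc2ccccc2)c(OC)c1)C(=O)N1[C@@H](Cc2ccccc2)COC1=O | intermediate
10 | (2R,3R)-2,3-bis(4-benzyloxy-3,5-dimethoxybenzyl)butane-1,4-diol | OC[C@H](Cc1cc(OC)c(OCc2ccccc2)c(OC)c1)[C@@H](Cc1cc(OC)c(OCc2ccccc2)c(OC)c1)CO | intermediate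
11 | (2R,3R)-2,3-bis(4-benzyloxy-3,5-dimethoxybenzyl)butane-1,4-diyl bis(methanesulfonate) | CS(=O)(=O)OC[C@H](Cc1cc(OC)c(OCc2ccccc2)c(OC)c1)[C@@H](Cc1cc(OC)c(OCc2ccccc2)c(OC)c1)COS(C)(=O)=O | intermediate
12 | (2R,3R)-1,4-bis(4-benzyloxy-3,5-dimethoxyphenyl)-2,3-dimethylbutane | COc1cc(cc(OC)c1OCc1ccccc1)C[C@@H](C)[C@H](C)Cc1cc(OC)c(OCc2ccccc2)c(OC)c1 | intermediate
13 | 4,4'-[(2R,3R)-2,3-dimethylbutane-1,4-diyl]bis(2,6-dimethoxyphenol), the C2-symmetric bisphenol | COc1cc(cc(OC)c1O)C[C@@H](C)[C@H](C)Cc1cc(OC)c(O)c(OC)c1 | intermediate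
14 | 7-deoxy spirodienone phenol, (7R,8R)-3-hydroxy-2,4,3',5'-tetramethoxy-7,8-dimethyl-6,7,8,9-tetrahydrospiro[benzo[7]annulene-5,1'-cyclohexa[2,5]dien]-4'-one (lignan locants 8R,8'R) | COC1=CC2(C=C(OC)C1=O)C[C@@H](C)[C@H](C)Cc1cc(OC)c(O)c(OC)c12 | intermediate
15 | para-quinone methide of 14 (C7=C1 double bond held in the seven-membered ring, ring carbonyl at C4, methyl-bearing stereocentres as in 14) | COC1=CC2(C=C(OC)C1=O)C[C@@H](C)[C@H](C)/C=C1/C=C(OC)C(=O)C(OC)=C12 | intermediate
16 | 7-hydroxy spirodienone phenol, (7R,8S,9R)-3,9-dihydroxy-2,4,3',5'-tetramethoxy-7,8-dimethyl-6,7,8,9-tetrahydrospiro[benzo[7]annulene-5,1'-cyclohexa[2,5]dien]-4'-one (lignan locants 7R,8S,8'R) | COC1=CC2(C=C(OC)C1=O)C[C@@H](C)[C@H](C)[C@@H](O)c1cc(OC)c(O)c(OC)c12 | intermediate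
17 | CNP0288561.1, (7R,8S,9R)-9-hydroxy-2,3,4,3',5'-pentamethoxy-7,8-dimethyl-6,7,8,9-tetrahydrospiro[benzo[7]annulene-5,1'-cyclohexa[2,5]dien]-4'-one (lignan locants 7R,8S,8'R) | COC1=CC2(C=C(OC)C1=O)C[C@@H](C)[C@H](C)[C@@H](O)c1cc(OC)c(OC)c(OC)c12 | target

**Step count and risks**

Total step count: 12. Longest linear sequence: 12 steps (1 to 17); the auxiliary 5 is purchased.

Steps most likely to fail:

1. Step 10. Oxidation may not stop at one phenol, because the product still carries a 2,6-dimethoxyphenol as electron-rich as those of the substrate. The phenoxenium ion may also lose a C7' proton to give an open-chain quinone methide, or be captured by the fluoroalcohol instead of the arene. The fallback desymmetrises with a protecting group before the oxidation, so that only one ring can be oxidised and the product has no free phenol. It sets out from 13: statistical mono-silylation (TBSCl 1 equiv, imidazole, DMF; unreacted bisphenol recycled) should give 4-[(2R,3R)-4-(4-tert-butyldimethylsilyloxy-3,5-dimethoxyphenyl)-2,3-dimethylbutyl]-2,6-dimethoxyphenol F1. PhI(OAc)2 in (CF3)2CHOH/CH2Cl2 with NaHCO3 then oxidises the only free phenol, and the silyloxy ring, still activated at C2 by its two methoxy groups, closes the same spiro ring to the O-silyl spirodienone F2. Bu4NF buffered with AcOH in THF at 0 °C removes the silyl group, and the fallback comes back to the route at 14.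

2. Step 11. Water may add to the quinone methide from the face syn to the C8 methyl group, or the facial preference may be low. The fallback corrects the configuration at C7 by SN2 inversion instead of relying on facial selectivity. It sets out from 14: the quinone methide 15 is hydrated as before, and the 7-epimeric alcohol (7S, OH cis to the C8 methyl) F3 is separated and methylated (MeI, K2CO3, acetone) to the 7-epimer of the target F4. A Mitsunobu reaction (PPh3, diisopropyl azodicarboxylate, 4-nitrobenzoic acid, THF, 0 °C to rt) should then give the inverted (7R) 4-nitrobenzoate F5, helped by the fact that the out-of-plane 4-methoxy group of a 3,4,5-trimethoxyphenyl ring stabilises a benzylic cation only weakly. Methanolysis (K2CO3, MeOH, rt) brings the fallback back to the route at 17.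

3. Step 5. Facial control in the C–C bond formation between the two enolate-derived partners may be incomplete and give the R,S dimer alongside the R,R one, or the titanium enolate may be quenched without coupling. The fallback builds the same diol by two sequential alkylations instead of a dimerisation. It sets out from 7: alkylation of its sodium enolate (NaN(SiMe3)2, THF, −78 °C) with tert-butyl bromoacetate should give (S)-4-benzyl-3-[(R)-2-(4-benzyloxy-3,5-dimethoxybenzyl)-4-tert-butoxy-4-oxobutanoyl]oxazolidin-2-one F6, with the same facial sense as in step 5. LiBH4 in THF/MeOH removes the auxiliary to give tert-butyl (R)-3-(4-benzyloxy-3,5-dimethoxybenzyl)-4-hydroxybutanoate F7, and CF3CO2H in CH2Cl2 closes it to (R)-4-(4-benzyloxy-3,5-dimethoxybenzyl)dihydrofuran-2(3H)-one F8. The electrophile is made from commercial syringaldehyde: BnBr, K2CO3, DMF gives 4-benzyloxy-3,5-dimethoxybenzaldehyde F9; NaBH4 in MeOH gives (4-benzyloxy-3,5-dimethoxyphenyl)methanol F10; PBr3 in CH2Cl2 at 0 °C gives 4-benzyloxy-3,5-dimethoxybenzyl bromide F11. The lithium enolate of F8 (LiN(iPr)2, THF, −78 °C) should be alkylated by F11 anti to the existing substituent to give (3R,4R)-3,4-bis(4-benzyloxy-3,5-dimethoxybenzyl)dihydrofuran-2(3H)-one F12. LiAlH4 in THF opens the lactone, and the fallback comes back to the route at 10.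

**Further compounds**

F1 | step 10 | 4-[(2R,3R)-4-(4-tert-butyldimethylsilyloxy-3,5-dimethoxyphenyl)-2,3-dimethylbutyl]-2,6-dimethoxyphenol | COc1cc(cc(OC)c1O)C[C@@H](C)[C@H](C)Cc1cc(OC)c(O[Si](C)(C)C(C)(C)C)c(OC)c1
F2 | step 10 | O-tert-butyldimethylsilyl ether of 14 | COC1=CC2(C=C(OC)C1=O)C[C@@H](C)[C@H](C)Cc1cc(OC)c(O[Si](C)(C)C(C)(C)C)c(OC)c12
F3 | step 11 | 7-epimer of 16 (7S, OH cis to the C8 methyl) | COC1=CC2(C=C(OC)C1=O)C[C@@H](C)[C@H](C)[C@H](O)c1cc(OC)c(O)c(OC)c12
F4 | step 11 | 7-epimer of 17 (7S) | COC1=CC2(C=C(OC)C1=O)C[C@@H](C)[C@H](C)[C@H](O)c1cc(OC)c(OC)c(OC)c12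
F5 | step 11 | 4-nitrobenzoate of 17 (7R) | COC1=CC2(C=C(OC)C1=O)C[C@@H](C)[C@H](C)[C@@H](OC(=O)c3ccc(cc3)[N+](=O)[O-])c1cc(OC)c(OC)c(OC)c12
F6 | step 5 | (S)-4-benzyl-3-[(R)-2-(4-benzyloxy-3,5-dimethoxybenzyl)-4-tert-butoxy-4-oxobutanoyl]oxazolidin-2-one | O=C(N1[C@@H](Cc2ccccc2)COC1=O)[C@H](Cc1cc(OC)c(OCc2ccccc2)c(OC)c1)CC(=O)OC(C)(C)C
F7 | step 5 | tert-butyl (R)-3-(4-benzyloxy-3,5-dimethoxybenzyl)-4-hydroxybutanoate | OC[C@H](Cc1cc(OC)c(OCc2ccccc2)c(OC)c1)CC(=O)OC(C)(C)C
F8 | step 5 | (R)-4-(4-benzyloxy-3,5-dimethoxybenzyl)dihydrofuran-2(3H)-one | O=C1C[C@@H](Cc2cc(OC)c(OCc3ccccc3)c(OC)c2)CO1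
F9 | step 5 | 4-benzyloxy-3,5-dimethoxybenzaldehyde | COc1cc(C=O)cc(OC)c1OCc1ccccc1
F10 | step 5 | (4-benzyloxy-3,5-dimethoxyphenyl)methanol | COc1cc(CO)cc(OC)c1OCc1ccccc1
F11 | step 5 | 4-benzyloxy-3,5-dimethoxybenzyl bromide | COc1cc(CBr)cc(OC)c1OCc1ccccc1
F12 | step 5 | (3R,4R)-3,4-bis(4-benzyloxy-3,5-dimethoxybenzyl)dihydrofuran-2(3H)-one | O=C1OC[C@H](Cc2cc(OC)c(OCc3ccccc3)c(OC)c2)[C@H]1Cc1cc(OC)c(OCc2ccccc2)c(OC)c1
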